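The readings come from a simulation on assumed constants, noise included.

The product in this flask has to be paid for in partner, so the number to read from the runs is what the partner buys.

| setting | midnight | spring | dawn | flask |
|---|---|---|---|---|
| substrate | 0.20 M | 0.20 M | 0.20 M | 0.20 M |
| partner | 0.12 M | 0.48 M | 0.24 M | 0.240 M |
| protic impurity | 0.20 M | 0.20 M | 0.20 M | 0.200 M |
| free catalyst | 0.11 mM | 0.11 mM | 0.11 mM | 0.11 mM |
| stray impurity | 44 µM | 44 µM | 88 µM | 44 µM |
| remark | run made earlier | run made earlier | run made earlier |  |
| time |  |  |  | 6.0 h |

- midnight (time / h: substrate / %, product / %): 0.333: 90.2, 10.0; 1.00: 78.5, 20.5; 1.50: 78.9, 22.8; 2.50: 77.5, 21.8; 4.00: 78.9, 22.8; 5.00: 76.7, 22.2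
- spring (time / h: substrate / %, product / %): 0.833: 64.6, 36.4; 1.50: 44.6, 55.8; 2.50: 24.2, 76.9; 3.00: 16.5, 82.7; 4.00: 7.9, 91.9; 5.00: 0.9, 95.2
- dawn (time / h: substrate / %, product / %): 0.417: 93.8, 5.5; 0.667: 91.0, 9.0; 1.33: 84.3, 15.9; 2.50: 78.3, 24.0; 5.00: 71.2, 29.1

(scatter of a reading: 1 percentage point)

1. why nothing more happens at 6.0 h, or that something still does (no working catalyst is left / all of the substrate has reacted / forward and back rates have come level / it is still moving / the partner has run out first)
2. part of the substrate gone at 6.0 h
3. the product standing at 6.0 h, as a percentage of the substrate charged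

- the reaction counts as stopped when no species that holds the substrate changes by six tenths of a point or more over the second half of the time

Substrate and product sum to the charge within the scatter, so conversion and product are one number. The midnight run holds still from 1.50 h to 5.00 h at a mean product of 22.4%, with substrate left. That is 0.0448 M from 0.12 M of partner, which gives a partner yield, product made per partner charged, of 37.3%. The spring run, with 0.48 M of partner and otherwise the same charges, runs on until 0.9% of substrate is left, so the midnight stop goes with the partner charge. The midnight run differs from the flask among the charges in partner alone. The dawn run has twice the stray impurity, so I leave it out. Taking that yield over unchanged is an assumption, since it was read at another partner charge; on it, my reckoning for the flask is 37.3% of 0.240 M, which is 44.8% of the substrate, stopped with the partner used up.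

The forecast differs from this: no working catalyst is left, with conversion 55% and product 55%. “So the catalyst dies, probably through the protic impurity, and partner protects it.”

The flask gives: the partner has run out first, with conversion 45.7% and product 45.7%.

    substrate + free catalyst ⇌ catalyst intermediate A (K = 12.0 M⁻¹, k = 6.13 M⁻¹ s⁻¹)
    catalyst intermediate A → catalyst intermediate B (k = 2.05 s⁻¹)
    partner + catalyst intermediate B → catalyst intermediate C (k = 9.22 M⁻¹ s⁻¹)
    catalyst intermediate C → catalyst intermediate D (k = 1.90 s⁻¹)
    catalyst intermediate D ⇌ free catalyst + product (K = 0.614 M, k = 11.5 s⁻¹)
    free catalyst + stray impurity → spent catalyst (k = 2820 M⁻¹ s⁻¹)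
    partner + protic impurity → quenched reagent (k = 0.00314 M⁻¹ s⁻¹)

In the flask the partner, the limiting reagent though more of it was charged than of substrate, ran down by two steps at once, with catalyst intermediate B and with the protic impurity, standing at 31.0% of its charge at 0.600 h and 0.117% at 3.00 h. After that the substrate stayed at 54.3%, and the 0.240 M of partner had become 0.149 M of quenched reagent and 0.0914 M of product, a yield of 38.1%. For the neighbour flask with 0.34 M of substrate, the yield 37.3% gives 26.3% of that substrate, and that flask made 28.6%.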